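**Plan**

1. Numbering: C1 is the lactone carbonyl carbon and C24 the OCH2 carbon; the only ring is the 25-membered lactone (ring O plus C1–C24), with no stereocentre and no C=C.
2. Retrosynthesis: C6–C9 are first raised to a 1,3-diyne (C6≡C7–C8≡C9); the C7–C8 σ-bond is then cut, opening the ring to an ester with two terminal alkynes; next the ester O–C1 bond; last C8≡C9, back to an aldehyde at C9.
3. Carbon sources: 16-hexadecanolide gives C9–C24 and the ring oxygen, hept-6-ynoic acid gives C1–C7, and one diazo carbon gives C8.
4. Forward: the C16 lactone is reduced and homologated in one pot to the C17 ω-alkynol and acylated with the C7 alkynoic acid; the ring is then formed by one oxidative alkyne–alkyne coupling that makes C7–C8, and hydrogenation returns C6–C9 to CH2.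
5. Enabling feature: C2–C23 is one unbranched, heteroatom-free polymethylene run, so C6–C9 can be carried at the alkyne level and erased without trace; the 25-membered ring holds the rigid six-atom rod C5–C10 without strain; the ester O–C1(=O) is inert to the coupling. This one event fixes the ring size exactly, since no carbon is lost and no bond migrates.
6. Stereochemistry: none to set; the target is achiral and nothing stereogenic survives the route.

Key step: step 3

**Step 1**
Reactants: 1 16-hexadecanolide
Product: 3 heptadec-16-yn-1-ol, via 16-hydroxyhexadecanal 2 (not isolated)
Conditions: i-Bu2AlH (1.1 equiv), CH2Cl2, −78 °C; MeOH, −78 → 0 °C; then K2CO3, dimethyl (1-diazo-2-oxopropyl)phosphonate, MeOH, 0 °C → rt; aq. KNaC4H4O6 work-up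
Reagents that add atoms: dimethyl (1-diazo-2-oxopropyl)phosphonate (Ohira–Bestmann reagent), COP(=O)(OC)C(=[N+]=[N-])C(C)=O
Why: Partial reduction of the lactone by i-Bu2AlH should stop at the aluminium hemiacetal at −78 °C, methanol should release the ω-hydroxy aldehyde, and Seyferth–Gilbert homologation with the Ohira–Bestmann reagent (tolerant of a free OH and of enolizable aldehydes) should add the single carbon that becomes C8 as a terminal alkyne, a one-pot ester reduction/homologation sequence with close precedent.

**Step 2**
Reactants: 3 heptadec-16-yn-1-ol; 4 hept-6-ynoic acid
Product: 5 heptadec-16-yn-1-yl hept-6-ynoate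
Conditions: DCC (1.1 equiv), DMAP (0.1 equiv), CH2Cl2, 0 °C → rt
Reagents that add atoms: none
Why: Steglich esterification (carbodiimide activation, DMAP acyl transfer) should join an unhindered primary alcohol and an unhindered acid under neutral conditions that leave both terminal alkynes untouched.

**Step 3**
Reactants: 5 heptadec-16-yn-1-yl hept-6-ynoate
Product: 6 tetracosa-6,8-diyn-24-olide
Conditions: Cu(OAc)2 (10 equiv), pyridine/Et2O 5:1, 45 °C; 5 added by syringe pump over 12 h (final 2 mM)
Reagents that add atoms: none
Why: Eglinton oxidative coupling: pyridine-assisted cupration of the two terminal C(sp)–H bonds (C7–H and C8–H) by Cu(OAc)2 gives alkynylcopper centres, and a dinuclear bis(alkynyl) intermediate should collapse to the C7–C8 σ-bond while two divalent copper centres are reduced to monovalent copper. The closest known reaction type is the high-dilution Eglinton/Glaser macrocyclization of α,ω-diyne esters to macrocyclic 1,3-diyne lactones. The one ring closed is the 25-membered lactone, closed end to end with both triple bonds endocyclic, the six collinear atoms C5–C10 being spanned without strain by the remaining 19-atom loop. No stereocentre and no alkene geometry is created. The selectivity needed is ring closure over intermolecular coupling to open-chain and cyclic oligomers, which slow addition into excess oxidant should secure; because the two reacting termini are the only C(sp)–H bonds of 5, no cross/homo or regiochemical question arises. The ester, its α-CH2 and the saturated chain are inert to Cu(OAc)2/pyridine, and the ring size is fixed exactly because no carbon is expelled and no multiple bond can migrate.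

**Step 4**
Reactants: 6 tetracosa-6,8-diyn-24-olide
Product: 7 24-tetracosanolide
Conditions: H2 (1 atm), 10% Pd/C, EtOAc, rt
Reagents that add atoms: none
Why: Heterogeneous catalytic hydrogenation should saturate both triple bonds (four equivalents of H2) without touching the lactone, whose C–O bonds are neither allylic, propargylic nor benzylic, and it creates no stereocentre.

**Compound list**
1 | 16-hexadecanolide (oxacycloheptadecan-2-one) | O=C1CCCCCCCCCCCCCCCO1 | starting material
2 | 16-hydroxyhexadecanal | O=CCCCCCCCCCCCCCCCO | intermediate
3 | heptadec-16-yn-1-ol | C#CCCCCCCCCCCCCCCCO | intermediate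
4 | hept-6-ynoic acid | C#CCCCCC(=O)O | starting material
5 | heptadec-16-yn-1-yl hept-6-ynoate | C#CCCCCC(=O)OCCCCCCCCCCCCCCCC#C | intermediate
6 | tetracosa-6,8-diyn-24-olide (oxacyclopentacosa-7,9-diyn-2-one) | O=C1CCCCC#CC#CCCCCCCCCCCCCCCCO1 | intermediate
7 | 24-tetracosanolide (oxacyclopentacosan-2-one) | O=C1CCCCCCCCCCCCCCCCCCCCCCCO1 | target

Total step count: 4. Longest linear sequence: 4 steps (1 → 3 → 5 → 6 → 7).

**Steps most likely to fail**

Step 3. Intermolecular alkyne coupling may outrun ring closure even under slow addition, giving open-chain and cyclic oligomers. The fallback moves the ring closure to the ester bond and makes C7–C8 intermolecularly. It sets out from alkynol 3 and acid 4. Bromination of the alkyne terminus of 3 (NBS, AgNO3 cat., acetone) should give 17-bromoheptadec-16-yn-1-ol F1. Cadiot–Chodkiewicz cross-coupling of F1 with hept-6-ynoic acid 4 (CuCl cat., NH2OH·HCl, aq. n-BuNH2, MeOH, 0 °C) should give 24-hydroxytetracosa-6,8-diynoic acid F2. Hydrogenation (H2, Pd/C, THF) should give 24-hydroxytetracosanoic acid F3. Yamaguchi macrolactonization (2,4,6-trichlorobenzoyl chloride, Et3N, THF; then DMAP, toluene, reflux, high dilution) then comes back to the route at the target 7.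

Step 1. The hydride reduction may run on to the diol or stop short, and the free hydroxy aldehyde may be lost to acetalization or oligomerization before it is homologated. The fallback sets out from lactone 1. Ring-opening aminolysis (MeNHOMe·HCl, i-PrMgCl, THF, −10 °C) should give 16-hydroxy-N-methoxy-N-methylhexadecanamide F4. Reduction with LiAlH4 (THF, 0 °C) passes through a chelated tetrahedral intermediate that cannot be reduced further and should come back to the route at 16-hydroxyhexadecanal 2. Compound 2 is then isolated and homologated to 3 with the Ohira–Bestmann reagent and K2CO3 in MeOH as in step 1.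

Step 4. Saturation may stall through poisoning of the palladium surface by copper or pyridine traces from step 3, leaving partly reduced lactones that are hard to separate. The fallback replaces surface catalysis by stoichiometric, metal-free diimide reduction (2,4,6-triisopropylbenzenesulfonyl hydrazide, Et3N, THF, rt → 40 °C, repeated charges). It sets out from 6 and comes back to the route at the target 7 without any new compound.

**Further compounds**
F1 | step 3 | 17-bromoheptadec-16-yn-1-ol | BrC#CCCCCCCCCCCCCCCCO
F2 | step 3 | 24-hydroxytetracosa-6,8-diynoic acid | OC(=O)CCCCC#CC#CCCCCCCCCCCCCCCCO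
F3 | step 3 | 24-hydroxytetracosanoic acid | OC(=O)CCCCCCCCCCCCCCCCCCCCCCCO
F4 | step 1 | 16-hydroxy-N-methoxy-N-methylhexadecanamide | CON(C)C(=O)CCCCCCCCCCCCCCCO
F0 | step 4 | none | none
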